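Rings are lettered A to E starting from the 3,5-dihydroxyphenoxy end. The C-4 hydroxyls of rings B, D and E are disconnected to C–H bonds. In the octamethyl 4-deoxy pentamer these three C-4–H bonds, each flanked by C-3–H and C-5–H, are the only aryl C–H bonds with no ortho substituent, whereas every C–H of rings A and C lies between two oxygens. One iridium-catalysed borylation should therefore convert exactly these three C–H bonds into C–B bonds, which are then oxidised to C–O. The precursor is assembled convergently from an A–B–C aryl bromide and a D–E phenol by SNAr, Baeyer–Villiger, Chan–Lam and Ullmann steps.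

Key step: step 7

Remark on the chemistry: in rings B and D, C-1 carries the ether oxygen to the preceding ring, C-2 the methoxy (later hydroxyl) group and C-6 the ether oxygen to the following ring. In ring E, C-1 carries its only ether oxygen. C-4 is para to C-1 in each case (systematic names number each ring from its own point of attachment). The target is achiral and has eleven free hydroxyls, so the borylation precursor carries eight methyl ethers and the last step cleaves exactly eight.

Step 1
Reactants: 1 2,6-dimethoxyphenol; 2 2-fluoro-6-methoxybenzaldehyde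
Product: 3 2-(2,6-dimethoxyphenoxy)-6-methoxybenzaldehyde
Conditions: K2CO3, DMA, 130 °C, N2
Reagents that add atoms: none
Why: Nucleophilic aromatic substitution (SNAr), in which the ortho-formyl group stabilises the Meisenheimer adduct at the fluorine-bearing carbon, is established for 2-fluorobenzaldehydes with hindered phenoxides and fixes the D–E ether position without any regiochemical choice.

Step 2
Reactants: 3 2-(2,6-dimethoxyphenoxy)-6-methoxybenzaldehyde
Product: 5 2-(2,6-dimethoxyphenoxy)-6-methoxyphenol, via aryl formate 4 (not isolated)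
Conditions: mCPBA, CH2Cl2, 0 °C to rt; aq NaHCO3 wash; then K2CO3 (cat.), MeOH, rt
Reagents that add atoms: mCPBA, O=C(OO)c1cccc(Cl)c1
Why: In this Baeyer–Villiger (Dakin-type) oxidation the electron-rich 2,6-dioxygenated aryl group should migrate in preference to hydrogen, and methanolysis of the formate unveils the C-1 hydroxyl of ring D between the methoxy and aryloxy groups.

Step 3
Reactants: 6 4-bromo-2,6-dimethoxyphenol; 2 2-fluoro-6-methoxybenzaldehyde
Product: 7 2-(4-bromo-2,6-dimethoxyphenoxy)-6-methoxybenzaldehyde
Conditions: K2CO3, DMA, 130 °C, N2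
Reagents that add atoms: none
Why: The same SNAr reaction forms the B–C ether, and the unactivated aryl bromide of ring C is a spectator because only the fluorine-bearing carbon is ortho to the formyl group.

Step 4
Reactants: 7 2-(4-bromo-2,6-dimethoxyphenoxy)-6-methoxybenzaldehyde
Product: 9 2-(4-bromo-2,6-dimethoxyphenoxy)-6-methoxyphenol, via aryl formate 8 (not isolated)
Conditions: mCPBA, CH2Cl2, 0 °C to rt; aq NaHCO3 wash; then K2CO3 (cat.), MeOH, rt
Reagents that add atoms: mCPBA, O=C(OO)c1cccc(Cl)c1
Why: Baeyer–Villiger oxidation with aryl migration followed by formate methanolysis should deliver the C-1 phenol of ring B, the aryl bromide being inert to the peracid.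

Step 5
Reactants: 9 2-(4-bromo-2,6-dimethoxyphenoxy)-6-methoxyphenol; 10 3,5-dimethoxyphenylboronic acid
Product: 11 5-bromo-2-[2-(3,5-dimethoxyphenoxy)-3-methoxyphenoxy]-1,3-dimethoxybenzene (A–B–C bromide)
Conditions: Cu(OAc)2 (2 equiv), pyridine, 4 Å MS, CH2Cl2, air, rt
Reagents that add atoms: none
Why: Chan–Lam coupling (transmetalation of the arylboronic acid to the copper phenoxide and reductive elimination from trivalent copper) forms the A–B ether at room temperature, where the bromide of ring C does not react, and the reaction type is known to accept di-ortho-substituted phenols.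

Step 6
Reactants: 11 A–B–C bromide; 5 2-(2,6-dimethoxyphenoxy)-6-methoxyphenol
Product: 12 2-[2-(3,5-dimethoxyphenoxy)-3-methoxyphenoxy]-5-[2-(2,6-dimethoxyphenoxy)-6-methoxyphenoxy]-1,3-dimethoxybenzene (octamethyl ether of the 4-deoxy pentamer)
Conditions: CuI (20 mol%), picolinic acid (40 mol%), K3PO4, DMSO, 100 °C, argon
Reagents that add atoms: none
Why: In this Ullmann-type diaryl ether coupling the bromide at C-4 of ring C has two ortho hydrogens, so the ligand-accelerated monovalent copper catalyst, a system suited to hindered phenols, should join it to the di-ortho-substituted phenol 5.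

Step 7
Reactants: 12 octamethyl ether of the 4-deoxy pentamer; 13 bis(pinacolato)diboron
Product: 14 tris(pinacolboronate) of the octamethyl 4-deoxy pentamer (pinacolboryl group at C-4 of ring B and ring D and ring E)
Conditions: [Ir(OMe)(cod)]2 (5 mol%), 3,4,7,8-tetramethyl-1,10-phenanthroline (10 mol%), B2pin2 (4.5 equiv), THF, 80 °C, sealed tube, argon
Reagents that add atoms: bis(pinacolato)diboron (second and third equivalents of 13), CC1(C)OB(OC1(C)C)B1OC(C)(C)C(C)(C)O1
Why: The trisboryl complex of trivalent iridium formed from [Ir(OMe)(cod)]2, the phenanthroline ligand and B2pin2 adds an aryl C–H bond oxidatively, reductive elimination forms the C–B bond, and B2pin2 regenerates the trisboryl species with release of pinacolborane, so each new C–B bond consumes one molecule of 13 and three are needed in all. The closest known reaction type is the sterically governed iridium-catalysed borylation of 1,2,3-trisubstituted arenes such as 1,2,3-trimethoxybenzene at C-5, applied here three times in one molecule. No ring is closed and no stereocentre is formed. The step needs site selectivity among fourteen aryl C–H bonds: the crowded catalyst does not engage a C–H bond ortho to a substituent, so the three C–H bonds of ring A, the two of ring C and C-3–H and C-5–H of rings B, D and E should stay untouched, and only the three C-4–H bonds react. Once C-4 is borylated every remaining aryl C–H bond is flanked on both sides, so over-borylation is self-limiting, and the sp3 C–H bonds of the methyl ethers are not attacked under these conditions.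

Step 8
Reactants: 14 tris(pinacolboronate) of the octamethyl 4-deoxy pentamer
Product: 15 octamethyl ether triol of the pentamer (free hydroxyl at C-4 of ring B and ring D and ring E)
Conditions: 30% aq H2O2, 2 M aq NaOH, THF, 0 °C; then aq Na2S2O3, pH 5, argon
Reagents that add atoms: hydrogen peroxide, OO
Why: In this standard oxidation of arylboronates hydroperoxide adds to boron, the aryl group migrates from boron to oxygen at the same carbon, and the borate ester hydrolyses to the phenol.

Step 9
Reactants: 15 octamethyl ether triol of the pentamer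
Product: 16 2-[2-(3,5-dihydroxyphenoxy)-3,5-dihydroxyphenoxy]-5-[2,4-dihydroxy-6-(2,4,6-trihydroxyphenoxy)phenoxy]benzene-1,3-diol (CNP0018313.0)
Conditions: BBr3 (16 equiv), CH2Cl2, −78 °C to rt, argon; MeOH, 0 °C; evaporation, Sephadex LH-20
Reagents that add atoms: none
Why: In this Lewis-acid ether cleavage BBr3 coordinates each methoxy oxygen and bromide removes the methyl group by SN2, whereas the diaryl ether bonds offer no sp3 carbon for attack and should survive.

Compound list
1 | 2,6-dimethoxyphenol | COc1cccc(OC)c1O | starting material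
2 | 2-fluoro-6-methoxybenzaldehyde | COc1cccc(F)c1C=O | starting material
3 | 2-(2,6-dimethoxyphenoxy)-6-methoxybenzaldehyde | COc1cccc(Oc2c(OC)cccc2OC)c1C=O | intermediate
4 | 2-(2,6-dimethoxyphenoxy)-6-methoxyphenyl formate | COc1cccc(Oc2c(OC)cccc2OC)c1OC=O | intermediate
5 | 2-(2,6-dimethoxyphenoxy)-6-methoxyphenol (D–E phenol) | COc1cccc(Oc2c(OC)cccc2OC)c1O | intermediate
6 | 4-bromo-2,6-dimethoxyphenol | COc1cc(Br)cc(OC)c1O | starting material
7 | 2-(4-bromo-2,6-dimethoxyphenoxy)-6-methoxybenzaldehyde | COc1cccc(Oc2c(OC)cc(Br)cc2OC)c1C=O | intermediate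
8 | 2-(4-bromo-2,6-dimethoxyphenoxy)-6-methoxyphenyl formate | COc1cccc(Oc2c(OC)cc(Br)cc2OC)c1OC=O | intermediate
9 | 2-(4-bromo-2,6-dimethoxyphenoxy)-6-methoxyphenol | COc1cccc(Oc2c(OC)cc(Br)cc2OC)c1O | intermediate
10 | 3,5-dimethoxyphenylboronic acid | COc1cc(OC)cc(B(O)O)c1 | starting material
11 | 5-bromo-2-[2-(3,5-dimethoxyphenoxy)-3-methoxyphenoxy]-1,3-dimethoxybenzene (A–B–C bromide) | COc1cc(OC)cc(Oc2c(OC)cccc2Oc2c(OC)cc(Br)cc2OC)c1 | intermediate
12 | 2-[2-(3,5-dimethoxyphenoxy)-3-methoxyphenoxy]-5-[2-(2,6-dimethoxyphenoxy)-6-methoxyphenoxy]-1,3-dimethoxybenzene (octamethyl ether of the 4-deoxy pentamer) | COc1cc(OC)cc(Oc2c(OC)cccc2Oc2c(OC)cc(Oc3c(OC)cccc3Oc3c(OC)cccc3OC)cc2OC)c1 | intermediate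
13 | bis(pinacolato)diboron | CC1(C)OB(OC1(C)C)B1OC(C)(C)C(C)(C)O1 | starting material
14 | tris(pinacolboronate) of the octamethyl 4-deoxy pentamer (pinacolboryl group at C-4 of ring B and ring D and ring E) | COc1cc(OC)cc(Oc2c(OC)cc(B3OC(C)(C)C(C)(C)O3)cc2Oc2c(OC)cc(Oc3c(OC)cc(B4OC(C)(C)C(C)(C)O4)cc3Oc3c(OC)cc(B4OC(C)(C)C(C)(C)O4)cc3OC)cc2OC)c1 | intermediate
15 | octamethyl ether triol of the pentamer (free hydroxyl at C-4 of ring B and ring D and ring E) | COc1cc(OC)cc(Oc2c(OC)cc(O)cc2Oc2c(OC)cc(Oc3c(OC)cc(O)cc3Oc3c(OC)cc(O)cc3OC)cc2OC)c1 | intermediate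
16 | 2-[2-(3,5-dihydroxyphenoxy)-3,5-dihydroxyphenoxy]-5-[2,4-dihydroxy-6-(2,4,6-trihydroxyphenoxy)phenoxy]benzene-1,3-diol (CNP0018313.0) | Oc1cc(O)cc(Oc2c(O)cc(O)cc2Oc2c(O)cc(Oc3c(O)cc(O)cc3Oc3c(O)cc(O)cc3O)cc2O)c1 | target

Total step count: 9. Longest linear sequence: 7 steps (steps 3, 4, 5, 6, 7, 8, 9, from 6 and 2 to 16).

Steps most likely to fail

Step 7. The catalyst may decay on this electron-rich, slowly reacting substrate before all three C-4–H bonds are borylated, leaving mixtures of mono-, bis- and tris-boronates that are hard to separate. The fallback gives up C–H functionalisation and carries the three oxygens in from the start by the same known reactions as steps 1 to 6. It sets out from 6 and 10 and uses commercial 2,4,6-trimethoxyphenol (COc1cc(OC)c(O)c(OC)c1) and 2-fluoro-4,6-dimethoxybenzaldehyde (COc1cc(F)c(C=O)c(OC)c1) in place of 1 and 2. SNAr of 2,4,6-trimethoxyphenol with the fluoroaldehyde (K2CO3, DMA, 140 °C) should give 2,4-dimethoxy-6-(2,4,6-trimethoxyphenoxy)benzaldehyde F1. Baeyer–Villiger oxidation with mCPBA gives the aryl formate F2, and methanolysis gives 2,4-dimethoxy-6-(2,4,6-trimethoxyphenoxy)phenol F3. In the same way 6 and the fluoroaldehyde give 2-(4-bromo-2,6-dimethoxyphenoxy)-4,6-dimethoxybenzaldehyde F4, then the aryl formate F5 and 2-(4-bromo-2,6-dimethoxyphenoxy)-4,6-dimethoxyphenol F6. Chan–Lam coupling of F6 with 10 gives 5-bromo-2-[2-(3,5-dimethoxyphenoxy)-3,5-dimethoxyphenoxy]-1,3-dimethoxybenzene F7. Ullmann coupling of F7 with F3 (CuI, picolinic acid, K3PO4, DMSO) gives the undecamethyl ether of the target F8. BBr3 as in step 9 then cleaves all eleven methyl ethers, and the fallback comes back to the route at 16. The price is slower ether couplings on more electron-rich rings.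

Step 6. Exchange of the bulky di-ortho-substituted phenoxide at copper may be slow, so that protodebromination of 11 and thermal decomposition outrun C–O bond formation. The fallback sets out from 11 and 5 and replaces the copper manifold by palladium-catalysed Buchwald–Hartwig etherification (Pd(OAc)2, 2-di-tert-butylphosphino-2',4',6'-triisopropylbiphenyl, K3PO4, toluene, 100 °C). Its mechanism differs: zerovalent palladium adds oxidatively into the C–Br bond, and reductive elimination from the aryl palladium phenoxide is helped by steric bulk. It passes through no new compound (F0) and comes back to the route at 12.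

Step 9. Cleavage of the eight methyl ethers may stop short, and the very polar, air-sensitive undecaphenol may be lost by oxidation during chromatography. The fallback sets out from 15. The crude product of the BBr3 treatment is not purified but acetylated (Ac2O, pyridine, DMAP, rt) to the undecaacetate of the target F9. This is stable on silica, so partially methylated material can be separated and resubmitted to BBr3. Acid-catalysed methanolysis (HCl in degassed MeOH, rt, argon) then removes the acetates without forming oxidisable phenoxides and comes back to the route at 16.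

Further compounds
F1 | step 7 | 2,4-dimethoxy-6-(2,4,6-trimethoxyphenoxy)benzaldehyde | COc1cc(OC)c(C=O)c(Oc2c(OC)cc(OC)cc2OC)c1
F2 | step 7 | 2,4-dimethoxy-6-(2,4,6-trimethoxyphenoxy)phenyl formate | COc1cc(OC)c(OC=O)c(Oc2c(OC)cc(OC)cc2OC)c1
F3 | step 7 | 2,4-dimethoxy-6-(2,4,6-trimethoxyphenoxy)phenol | COc1cc(OC)c(O)c(Oc2c(OC)cc(OC)cc2OC)c1
F4 | step 7 | 2-(4-bromo-2,6-dimethoxyphenoxy)-4,6-dimethoxybenzaldehyde | COc1cc(OC)c(C=O)c(Oc2c(OC)cc(Br)cc2OC)c1
F5 | step 7 | 2-(4-bromo-2,6-dimethoxyphenoxy)-4,6-dimethoxyphenyl formate | COc1cc(OC)c(OC=O)c(Oc2c(OC)cc(Br)cc2OC)c1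
F6 | step 7 | 2-(4-bromo-2,6-dimethoxyphenoxy)-4,6-dimethoxyphenol | COc1cc(OC)c(O)c(Oc2c(OC)cc(Br)cc2OC)c1
F7 | step 7 | 5-bromo-2-[2-(3,5-dimethoxyphenoxy)-3,5-dimethoxyphenoxy]-1,3-dimethoxybenzene | COc1cc(OC)cc(Oc2c(OC)cc(OC)cc2Oc2c(OC)cc(Br)cc2OC)c1
F8 | step 7 | undecamethyl ether of the target | COc1cc(OC)cc(Oc2c(OC)cc(OC)cc2Oc2c(OC)cc(Oc3c(OC)cc(OC)cc3Oc3c(OC)cc(OC)cc3OC)cc2OC)c1
F0 | step 6 | none | none
F9 | step 9 | undecaacetate of the target | CC(=O)Oc1cc(OC(C)=O)cc(Oc2c(OC(C)=O)cc(OC(C)=O)cc2Oc2c(OC(C)=O)cc(Oc3c(OC(C)=O)cc(OC(C)=O)cc3Oc3c(OC(C)=O)cc(OC(C)=O)cc3OC(C)=O)cc2OC(C)=O)c1
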